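The flavone is cut across ring C at O1–C8a and C4–C4a. Ring A carries methoxy groups on all four of C5–C8, so its C4a–C8a edge corresponds to the triple bond of symmetrical 3,4,5,6-tetramethoxybenzyne, whose two aryne carbons are equivalent; O1, C4, C3, C2 and ring B come from a 3-arylpropiolic acid. In one operation the aryne inserts into the acid C–O bond and the freed phenoxide closes ring C onto the alkyne, joining both halves without any regiochemical question. The precursors are an ortho-silylaryl triflate built from 1,2,3,4-tetramethoxybenzene and a propiolic acid whose two ring B phenols are masked as benzyl ethers.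

Key step: step 7

Remark: compounds 1 and 9 are taken as catalogue materials; all organolithium steps are run under argon in dry solvents.

Step 1
Reactants: 1 1,2,3,4-tetramethoxybenzene
Product: 4 2,3,4,5-tetramethoxyphenol, via 2,3,4,5-tetramethoxyphenyllithium 2 (not isolated), via dimethyl arylboronate 3 (not isolated)
Conditions: n-BuLi, TMEDA, THF, 0 °C; B(OMe)3, −78 °C → rt; AcOH, 30% aq. H2O2, 0 °C → rt
Reagents that add atoms: n-butyllithium, [Li]CCCC (lithium of 2); trimethyl borate, COB(OC)OC (boron group of 3); hydrogen peroxide, OO (phenol oxygen of 4)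
Why: Directed ortho-metalation, in which a flanking methoxy group and TMEDA steer n-BuLi to one of the two equivalent ring hydrogens of 1, followed by borate quench and peroxide-induced 1,2-aryl shift from boron to oxygen, should give the phenol under mildly acidic conditions that spare the very electron-rich ring.

Step 2
Reactants: 4 2,3,4,5-tetramethoxyphenol
Product: 5 2-bromo-3,4,5,6-tetramethoxyphenol
Conditions: NBS (1.0 equiv), CH2Cl2, −30 → 0 °C, dark
Reagents that add atoms: N-bromosuccinimide, O=C1CCC(=O)N1Br
Why: Electrophilic aromatic bromination can give only one monobromide because the single unsubstituted ring carbon lies ortho to the hydroxyl, and one equivalent of NBS in a cold anhydrous medium limits oxidation of the phenol to quinones.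

Step 3
Reactants: 5 2-bromo-3,4,5,6-tetramethoxyphenol
Product: 8 2,3,4,5-tetramethoxy-6-(trimethylsilyl)phenyl trifluoromethanesulfonate, via aryl trimethylsilyl ether 6 (not isolated), via lithium 2-silylphenoxide 7 (not isolated)
Conditions: HMDS, THF, 65 °C, then evaporation; n-BuLi, THF, −100 → −78 °C; Tf2O, −100 → −78 °C
Reagents that add atoms: hexamethyldisilazane, C[Si](C)(C)N[Si](C)(C)C; n-butyllithium, [Li]CCCC (lithium of 7); trifluoromethanesulfonic anhydride, O=S(=O)(OS(=O)(=O)C(F)(F)F)C(F)(F)F
Why: O-Silylation, then bromine–lithium exchange with retro-Brook 1,3-migration of silicon from oxygen to the ortho carbanion and O-triflation of the released phenoxide is the standard entry to ortho-silylaryl triflates, and a methoxy group beside the silyl or the triflate position is already tolerated in simpler methoxybenzyne precursors.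

Step 4
Reactants: 9 2,4-dihydroxy-5-methoxybenzaldehyde
Product: 10 2,4-bis(benzyloxy)-5-methoxybenzaldehyde
Conditions: BnBr (2.5 equiv), K2CO3, DMF, 60 °C
Reagents that add atoms: benzyl bromide, BrCc1ccccc1
Why: Williamson etherification with excess bromide and gentle warming should alkylate both phenols, including the C2 hydroxyl that is hydrogen-bonded to the aldehyde.

Step 5
Reactants: 10 2,4-bis(benzyloxy)-5-methoxybenzaldehyde; 11 carbon tetrabromide
Product: 12 1,5-bis(benzyloxy)-2-(2,2-dibromovinyl)-4-methoxybenzene
Conditions: CBr4, PPh3, Zn dust, CH2Cl2, rt (ylide preformed); then 10, 0 °C → rt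
Reagents that add atoms: carbon tetrabromide (compound 11), BrC(Br)(Br)Br
Why: Corey–Fuchs dibromo-olefination, a Wittig reaction of Ph3P=CBr2 generated from PPh3, CBr4 and Zn, runs under neutral conditions that leave the benzyl ethers and the electron-rich ring untouched.

Step 6
Reactants: 12 1,5-bis(benzyloxy)-2-(2,2-dibromovinyl)-4-methoxybenzene; 13 carbon dioxide
Product: 15 3-[2,4-bis(benzyloxy)-5-methoxyphenyl]prop-2-ynoic acid, via lithium arylacetylide 14 (not isolated)
Conditions: n-BuLi (2.2 equiv), THF, −78 °C; dry CO2, −78 → 0 °C; cold 1 M HCl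
Reagents that add atoms: n-butyllithium, [Li]CCCC (lithium of 14); carbon dioxide (compound 13), O=C=O
Why: In the second stage of the Corey–Fuchs homologation, bromine–lithium exchange, loss of LiBr with 1,2-hydride shift (Fritsch–Buttenberg–Wiechell) and deprotonation by the second equivalent give the lithium acetylide, which CO2 carboxylates, while the low temperature keeps n-BuLi away from the benzyl ethers.

Step 7
Reactants: 8 2,3,4,5-tetramethoxy-6-(trimethylsilyl)phenyl trifluoromethanesulfonate; 15 3-[2,4-bis(benzyloxy)-5-methoxyphenyl]prop-2-ynoic acid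
Product: 18 2-[2,4-bis(benzyloxy)-5-methoxyphenyl]-5,6,7,8-tetramethoxy-4H-chromen-4-one, via 3,4,5,6-tetramethoxybenzyne 16 (not isolated), via caesium 2-ynoylphenoxide 17 (not isolated)
Conditions: 8 (1.5 equiv), CsF (4 equiv), THF, sealed tube, 125 °C
Reagents that add atoms: caesium fluoride, [Cs+].[F-] (caesium of 17)
Why: Fluoride strips the silyl group from 8 and triflate leaves, giving symmetrical aryne 16; the caesium carboxylate of 15 adds to it, the aryl anion thus formed attacks its own ester carbonyl through a four-membered transition state, and collapse gives ortho-acyl phenoxide 17, a net insertion of the aryne into the acyl C–O bond that forms O1–C8a and C4–C4a. The phenoxide then adds to the β-carbon of the ynone (O1–C2) and protonation at C3 delivers the flavone. The closest known reaction type is the fluoride-mediated C–O insertion of arynes from ortho-silylaryl triflates into carboxylic acids, which with 3-arylpropiolic acids gives flavones directly, here applied to a more highly oxygenated aryne. Ring C is the only ring closed, by 6-endo-dig oxa-Michael addition, and no stereocentre is created. The step needs acyl transfer to outrun protonation of the aryl anion (which would stop at the aryl ester) and 6-endo to beat 5-exo closure: the first is favoured by the aprotic medium, the high temperature and the methoxy group beside the carbanion that stabilises it long enough to reach the carbonyl, the second by the polarisation of the ynone towards its β-carbon, while regiochemistry of aryne attack is moot because both aryne carbons are equivalent. With both ring B phenols benzylated the carboxylate is the only nucleophile offered to the aryne, and any ynone left open would be closed by stirring the crude product with K2CO3 in methanol before purification.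

Step 8
Reactants: 18 2-[2,4-bis(benzyloxy)-5-methoxyphenyl]-5,6,7,8-tetramethoxy-4H-chromen-4-one
Product: 19 2-(2,4-dihydroxy-5-methoxyphenyl)-5,6,7,8-tetramethoxy-4H-chromen-4-one (target CNP0237834.0)
Conditions: H2 (1 atm), 10% Pd/C, EtOAc–MeOH, rt, followed by TLC
Reagents that add atoms: none
Why: In heterogeneous hydrogenolysis of aryl benzyl ethers, benzylic C–O cleavage on palladium is much faster than saturation of the vinylogous-ester C2–C3 bond of ring C and the methyl ethers are inert, so stopping when the mono-benzyl ether has disappeared should give the diphenol.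

Compound list
1 | 1,2,3,4-tetramethoxybenzene | COc1ccc(OC)c(OC)c1OC | starting material
2 | 2,3,4,5-tetramethoxyphenyllithium | [Li]c1cc(OC)c(OC)c(OC)c1OC | intermediate
3 | dimethyl (2,3,4,5-tetramethoxyphenyl)boronate | COB(OC)c1cc(OC)c(OC)c(OC)c1OC | intermediate
4 | 2,3,4,5-tetramethoxyphenol | COc1cc(O)c(OC)c(OC)c1OC | intermediate
5 | 2-bromo-3,4,5,6-tetramethoxyphenol | COc1c(OC)c(OC)c(Br)c(O)c1OC | intermediate
6 | (2-bromo-3,4,5,6-tetramethoxyphenoxy)trimethylsilane | COc1c(OC)c(OC)c(Br)c(O[Si](C)(C)C)c1OC | intermediate
7 | lithium 2,3,4,5-tetramethoxy-6-(trimethylsilyl)phenoxide | [Li+].[O-]c1c(OC)c(OC)c(OC)c(OC)c1[Si](C)(C)C | intermediate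
8 | 2,3,4,5-tetramethoxy-6-(trimethylsilyl)phenyl trifluoromethanesulfonate | COc1c(OC)c(OC)c(OS(=O)(=O)C(F)(F)F)c([Si](C)(C)C)c1OC | intermediate
9 | 2,4-dihydroxy-5-methoxybenzaldehyde | COc1cc(C=O)c(O)cc1O | starting material
10 | 2,4-bis(benzyloxy)-5-methoxybenzaldehyde | COc1cc(C=O)c(OCc2ccccc2)cc1OCc1ccccc1 | intermediate
11 | carbon tetrabromide | BrC(Br)(Br)Br | starting material
12 | 1,5-bis(benzyloxy)-2-(2,2-dibromovinyl)-4-methoxybenzene | COc1cc(C=C(Br)Br)c(OCc2ccccc2)cc1OCc1ccccc1 | intermediate
13 | carbon dioxide | O=C=O | starting material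
14 | lithium [2,4-bis(benzyloxy)-5-methoxyphenyl]acetylide | [Li]C#Cc1cc(OC)c(OCc2ccccc2)cc1OCc1ccccc1 | intermediate
15 | 3-[2,4-bis(benzyloxy)-5-methoxyphenyl]prop-2-ynoic acid | COc1cc(C#CC(=O)O)c(OCc2ccccc2)cc1OCc1ccccc1 | intermediate
16 | 3,4,5,6-tetramethoxybenzyne | COC1=C(OC)C(OC)=C(OC)C#C1 | intermediate
17 | caesium 2-{3-[2,4-bis(benzyloxy)-5-methoxyphenyl]prop-2-ynoyl}-3,4,5,6-tetramethoxyphenoxide | [Cs+].[O-]c1c(OC)c(OC)c(OC)c(OC)c1C(=O)C#Cc1cc(OC)c(OCc2ccccc2)cc1OCc1ccccc1 | intermediate
18 | 2-[2,4-bis(benzyloxy)-5-methoxyphenyl]-5,6,7,8-tetramethoxy-4H-chromen-4-one | COc1cc(-c2cc(=O)c3c(OC)c(OC)c(OC)c(OC)c3o2)c(OCc2ccccc2)cc1OCc1ccccc1 | intermediate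
19 | 2-(2,4-dihydroxy-5-methoxyphenyl)-5,6,7,8-tetramethoxy-4H-chromen-4-one (CNP0237834.0) | COc1cc(-c2cc(=O)c3c(OC)c(OC)c(OC)c(OC)c3o2)c(O)cc1O | target

Total step count: 8 steps.
Longest linear sequence: 5 steps (steps 1, 2, 3, 7, 8; the ring B branch, steps 4, 5, 6, 7, 8, is equally long).

Steps most likely to fail

1. Step 7. The aryl anion may be protonated before acyl transfer, so that the reaction stops at the aryl ester. The electron-rich propiolate may lose CO2 at 125 °C, or carboxylate attack on the doubly methoxy-flanked aryne may be too slow. The fallback builds ring C classically, setting out from phenol 4 and aldehyde 10 and coming back at 18. Ortho-acetylation of 4 at its only free position (AcOH, BF3·OEt2, 80 °C) would give 1-(2-hydroxy-3,4,5,6-tetramethoxyphenyl)ethan-1-one F1. Claisen–Schmidt condensation of F1 with 10 (KOH, EtOH, rt) would give (E)-3-[2,4-bis(benzyloxy)-5-methoxyphenyl]-1-(2-hydroxy-3,4,5,6-tetramethoxyphenyl)prop-2-en-1-one F2. Oxidative cyclisation of F2 with catalytic I2 in DMSO at 120 °C would then deliver flavone 18.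

2. Step 3. Silicon migration from oxygen to carbon may be incomplete in the crowded, fully substituted ring, which would show as protodebromination on work-up. n-BuLi may attack silicon, or triflation of the doubly flanked phenoxide may be sluggish. The fallback sets out from phenol 4 and comes back at 8; it also avoids the electrophilic bromination of step 2. It places silicon on carbon directly by carbamate-directed ortho-lithiation. Treatment of 4 with isopropyl isocyanate and Et3N in CH2Cl2 would give 2,3,4,5-tetramethoxyphenyl N-isopropylcarbamate F3. N-Silylation in the flask (TMSOTf, TMEDA, Et2O), lithiation of the only ring hydrogen (n-BuLi, TMEDA, −78 °C), quench with TMSCl and acidic work-up would give 2,3,4,5-tetramethoxy-6-(trimethylsilyl)phenyl N-isopropylcarbamate F4. Cleavage of the carbamate with DBU and Et2NH in MeCN at 40 °C would release 2,3,4,5-tetramethoxy-6-(trimethylsilyl)phenol F5, which would be triflated in the same flask with PhNTf2 to give 8.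

3. Step 8. The C2–C3 double bond of ring C may be partly saturated while the hindered ether next to the ring junction is still being cleaved, or the catalyst may stall at the mono-benzyl stage. The fallback sets out from 18 and comes back at 19 and replaces reductive cleavage with acidolysis. Trifluoroacetic acid with pentamethylbenzene as benzyl-cation scavenger (rt to 40 °C) should remove both benzyl groups. It cannot reduce the pyranone, and it leaves the methyl ethers, including the one at C5 beside the carbonyl, untouched.

Further compounds
F1 | step 7 | 1-(2-hydroxy-3,4,5,6-tetramethoxyphenyl)ethan-1-one | CC(=O)c1c(O)c(OC)c(OC)c(OC)c1OC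
F2 | step 7 | (E)-3-[2,4-bis(benzyloxy)-5-methoxyphenyl]-1-(2-hydroxy-3,4,5,6-tetramethoxyphenyl)prop-2-en-1-one | COc1cc(/C=C/C(=O)c2c(O)c(OC)c(OC)c(OC)c2OC)c(OCc2ccccc2)cc1OCc1ccccc1
F3 | step 3 | 2,3,4,5-tetramethoxyphenyl N-isopropylcarbamate | CC(C)NC(=O)Oc1cc(OC)c(OC)c(OC)c1OC
F4 | step 3 | 2,3,4,5-tetramethoxy-6-(trimethylsilyl)phenyl N-isopropylcarbamate | CC(C)NC(=O)Oc1c(OC)c(OC)c(OC)c(OC)c1[Si](C)(C)C
F5 | step 3 | 2,3,4,5-tetramethoxy-6-(trimethylsilyl)phenol | COc1c(OC)c(OC)c(O)c([Si](C)(C)C)c1OC
F0 | step 8 | none | none
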